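**Retrosynthetic overview** (heptane numbering: C1 = CHBr, C2 = the other oxirane carbon, C3 = CBr2)
1. Hexanal 1, through imines 2 and 3, is the source of fragment A, 2,2-dibromohexanal 4 (C2–C7).
2. Dibromomethane 5, through carbenoid 6, is the source of fragment B, (dibromomethyl)trimethylsilane 7 (C1).
3. Key disconnection C1–C2: an enantioselective copper-catalysed coupling of 4 with 7 gives silyl ether 8 and sets C2.
4. Disconnection C1–O: alkoxide 9 displaces one diastereotopic bromide at C1 to give target 10, which sets C1 (trans).
5. Ring order: the oxirane is the only ring and is formed last, in the coupling flask.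

Assumption: the facial sense of the new catalyst cannot be known beforehand. (R)-DTBM-SEGPHOS (L*) is written for Si-face attack on 4, and its antipode is used if the opposite sense is found.

**Step 1**
Reactants: 1 hexanal
Product: 4 2,2-dibromohexanal, via imine 2 (not isolated), via dibromoimine 3 (not isolated)
Conditions: t-BuNH2 (1.0 equiv), 4 Å MS, CH2Cl2, 0 °C to rt; NBS (2.1 equiv), 0 °C to rt; 2 M aq HCl, rt; distil
Reagents that add atoms: N-bromosuccinimide O=C1CCC(=O)N1Br; water O
Why: Imine–enamine tautomerism lets NBS brominate the α-carbon of the N-tert-butyl aldimine twice (α-halogenation of an aldimine) without the aldol and oxidation side reactions of the free aldehyde, acid hydrolysis of the non-enolisable dibromoimine then returns the aldehyde and the amine auxiliary, and no stereocentre is formed.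

**Step 2**
Reactants: 5 dibromomethane
Product: 7 (dibromomethyl)trimethylsilane, via dibromomethyllithium 6 (not isolated)
Conditions: 5 (1.3 equiv), Me3SiCl (1.1 equiv, present from the start), LiN(i-Pr)2 (1.0 equiv, commercial solution, slow addition), THF/Et2O, −95 °C to rt; distil
Reagents that add atoms: chlorotrimethylsilane C[Si](C)(C)Cl
Why: Deprotonation of CH2Br2 gives the lithium carbenoid, which the Me3SiCl already in the flask traps before α-elimination can occur (in situ quench silylation of a carbenoid), and no stereocentre is formed.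

**Step 3**
Reactants: 4 2,2-dibromohexanal; 7 (dibromomethyl)trimethylsilane
Product: 10 (2R,3S)-2-bromo-3-(1,1-dibromopentyl)oxirane, via silyl ether 8 (not isolated), via ammonium alkoxide 9 (not isolated)
Conditions: CuOt-Bu (5 mol %), (R)-DTBM-SEGPHOS (5.5 mol %, premixed), 7 (1.05 equiv), toluene/THF 4:1, −40 °C; then n-Bu4NF (1.1 equiv, 1.0 M in THF), −78 to −20 °C; pH 7 buffer, pentane; Florisil, 0 °C
Reagents that add atoms: none
Why: Proposed new method: an enantioselective copper-catalysed cross-coupling of a (dihalomethyl)silane with an aldehyde, in which the monovalent copper alkoxide L*CuOt-Bu takes over the CHBr2 group of 7 by Si-to-Cu transmetalation (driven by the Si–O bond), the soft L*CuCHBr2 adds to the Si face of the non-enolisable and very electrophilic aldehyde 4 inside the DTBM-SEGPHOS pocket (H against the large CBr2Bu group is an easy steric choice) to form the C1–C2 bond and the (S) centre at C2, and the hindered copper alkoxide is silylated by the next molecule of 7, which returns L*CuCHBr2 and gives 8 with no free alkoxide or fluoride present to start a racemic silicate chain; n-Bu4NF then frees alkoxide 9, which closes the oxirane by 3-exo-tet SN2 displacement (Darzens-type halohydrin closure) at the less hindered C1 rather than at the fully substituted C3, expelling the diastereotopic bromide whose loss leaves Br anti to the dibromopentyl group, so that C1 becomes (R) (trans) while C2 is untouched, and any cis isomer is drained to trans by reversible bromide opening at C1; the closest known reaction types are the racemic fluoride-triggered addition of (dihalomethyl)silanes to aldehydes and the CuF/bisphosphine-catalysed enantioselective addition of alkenyl-, aryl- and cyanomethylsilanes to aldehydes.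

**Compound list**
1 | hexanal | CCCCCC=O | starting material
2 | (E)-N-tert-butylhexan-1-imine | CCCCC/C=N/C(C)(C)C | intermediate
3 | (E)-N-tert-butyl-2,2-dibromohexan-1-imine | CCCCC(Br)(Br)/C=N/C(C)(C)C | intermediate
4 | 2,2-dibromohexanal | CCCCC(Br)(Br)C=O | intermediate
5 | dibromomethane | BrCBr | starting material
6 | (dibromomethyl)lithium | [Li]C(Br)Br | intermediate
7 | (dibromomethyl)trimethylsilane | C[Si](C)(C)C(Br)Br | intermediate
8 | {[(2S)-1,1,3,3-tetrabromoheptan-2-yl]oxy}trimethylsilane | CCCCC(Br)(Br)[C@@H](O[Si](C)(C)C)C(Br)Br | intermediate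
9 | tetrabutylammonium (2S)-1,1,3,3-tetrabromoheptan-2-olate | CCCCC(Br)(Br)[C@@H]([O-])C(Br)Br.CCCC[N+](CCCC)(CCCC)CCCC | intermediate
10 | (2R,3S)-2-bromo-3-(1,1-dibromopentyl)oxirane (trans) | CCCCC(Br)(Br)[C@H]1O[C@@H]1Br | target

**Total step count:** 3
**Longest linear sequence:** 2 (1 → 4 → 10 or 5 → 7 → 10)

**Steps most likely to fail**

Step 3 (the new coupling).
- Risks:
  - bromine transfer from 4 to the copper carbenoid
  - a racemic background addition
  - early ring closure that parks the catalyst as CuBr
  - closure at C3 instead of C1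
- The fallback uses known chemistry only. It sets out from 4, with carbenoid 6 made from 5 as in step 2 but without Me3SiCl, and comes back at 10. Carbenoid 6 is added to 4 in THF at −95 °C to give lithium 1,1,3,3-tetrabromoheptan-2-olate F1, which is quenched cold with AcOH to racemic 1,1,3,3-tetrabromoheptan-2-ol F2. Dess–Martin oxidation gives 1,1,3,3-tetrabromoheptan-2-one F3. Corey–Bakshi–Shibata reduction with (R)-Me-CBS oxazaborolidine and catecholborane in toluene at −78 °C treats CBr2Bu as the large group, as in the reduction of trihalomethyl ketones, and gives (2S)-1,1,3,3-tetrabromoheptan-2-ol F4. NaH in THF at 0 °C forms sodium (2S)-1,1,3,3-tetrabromoheptan-2-olate F5, which closes to 10.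

Step 1.
- Risks:
  - an incomplete second bromination
  - slow hydrolysis of the hindered dibromoimine
  - hydrate formation
- The fallback sets out from 5 and comes back at 4. It builds the C2–C3 bond by carbenoid formylation instead of halogenating an aldehyde. Carbenoid 6 is alkylated with 1-iodobutane (THF/DMPU, −90 °C to rt) to give 1,1-dibromopentane F6. LiN(i-Pr)2 at −100 °C gives (1,1-dibromopentyl)lithium F7, which methyl formate traps as lithium 2,2-dibromo-1-methoxyhexan-1-olate F8. Cold HCl in Et2O collapses this adduct to 4.

Step 2.
- Risks: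
  - double silylation of the more acidic product
  - decomposition of the carbenoid
- The fallback sets out from 5 and comes back at 9. It changes the C1 donor from silicon to boron. Carbenoid 6 is generated in the presence of 2-isopropoxy-4,4,5,5-tetramethyl-1,3,2-dioxaborolane to give lithium (dibromomethyl)(isopropoxy)(pinacolato)borate F9. Anhydrous HCl converts it into 2-(dibromomethyl)-4,4,5,5-tetramethyl-1,3,2-dioxaborolane F10. This donor replaces 7 in step 3 (B-to-Cu transmetalation, same catalyst) and gives with 4 the boric ester 2-{[(2S)-1,1,3,3-tetrabromoheptan-2-yl]oxy}-4,4,5,5-tetramethyl-1,3,2-dioxaborolane F11, from which n-Bu4NF frees 9.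

**Further compounds**
F1 | step 3 | lithium 1,1,3,3-tetrabromoheptan-2-olate (racemic) | CCCCC(Br)(Br)C([O-])C(Br)Br.[Li+]
F2 | step 3 | racemic 1,1,3,3-tetrabromoheptan-2-ol | CCCCC(Br)(Br)C(O)C(Br)Br
F3 | step 3 | 1,1,3,3-tetrabromoheptan-2-one | CCCCC(Br)(Br)C(=O)C(Br)Br
F4 | step 3 | (2S)-1,1,3,3-tetrabromoheptan-2-ol | CCCCC(Br)(Br)[C@@H](O)C(Br)Br
F5 | step 3 | sodium (2S)-1,1,3,3-tetrabromoheptan-2-olate | CCCCC(Br)(Br)[C@@H]([O-])C(Br)Br.[Na+]
F6 | step 1 | 1,1-dibromopentane | CCCCC(Br)Br
F7 | step 1 | (1,1-dibromopentyl)lithium | [Li]C(Br)(Br)CCCC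
F8 | step 1 | lithium 2,2-dibromo-1-methoxyhexan-1-olate (racemic) | CCCCC(Br)(Br)C([O-])OC.[Li+]
F9 | step 2 | lithium (dibromomethyl)(isopropoxy)(pinacolato)borate | CC(C)O[B-]1(C(Br)Br)OC(C)(C)C(C)(C)O1.[Li+]
F10 | step 2 | 2-(dibromomethyl)-4,4,5,5-tetramethyl-1,3,2-dioxaborolane | BrC(Br)B1OC(C)(C)C(C)(C)O1
F11 | step 2 | 2-{[(2S)-1,1,3,3-tetrabromoheptan-2-yl]oxy}-4,4,5,5-tetramethyl-1,3,2-dioxaborolane | CCCCC(Br)(Br)[C@@H](OB1OC(C)(C)C(C)(C)O1)C(Br)Br
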